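**Plan**
1. Target read as ent-epiafzelechin-(4β→8)-epiafzelechin-(4α→8)-(2S,3S,4R)-flavan-3,4-diol: in the upper and middle units H-2, H-3 and H-4 are all cis; the lower unit is a 2,3-cis-3,4-trans diol.
2. Retrosynthesis: in the middle unit, then in the upper unit, C4–H goes back to a tertiary C4–OH, the C3–C4 bond of ring C is cut to a C4 diaryl ketone plus a C3 aldehyde still held on O1, and the C4–aryl bond is cut to ArLi + ArCHO; the lower flavan-3,4-diol is made separately as an 8-bromide.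
3. Forward: the chain grows from the bottom. 8-Lithio lower unit + middle-unit aldehyde → diaryl ketone → vinyl cleaved to CHO → SmI2 pinacol closure of middle ring C; the same four operations with the upper-unit block close upper ring C; one double ionic deoxygenation, desilylation and hydrogenolysis finish.
4. Enabling feature: C4 of the middle unit is bonded to two 2,6-dioxygenated benzene rings (C4a of its own ring A and C8 of ring A of the lower unit) and is tied to C3 through C4a–C8a–O1–C2. It can therefore act as a diaryl ketone/ketyl for the ring closure and later as a doubly stabilised benzylic cation for stereocontrolled hydride capture.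
5. Stereochemistry: every C2 from iridium-catalysed asymmetric allylic etherification (ligand antipodes give the 2R middle and the 2S upper/lower series); C3 of the middle and upper units from the chelated pinacol closures; both interflavan C4 centres from hydride delivery anti to O3; lower-unit C3 from LiBH(s-Bu)3 reduction of the 3-ketone and its C4–OH from DDQ/water anti to O3.

Key step: step 19

Remark: L denotes O,O′-(1,1′-binaphthalene-2,2′-diyl) N,N-bis(1-phenylethyl)phosphoramidite; "L-a" is defined as the antipode that gives the (S)-ether and "L-b" as its mirror image (the sense of induction is to be confirmed on a small scale).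

**Route**

Step 1
Reactants: 1 2,4,6-trihydroxybenzaldehyde
Product: 2 4,6-bis(benzyloxy)-2-hydroxybenzaldehyde
Conditions: BnBr (2.0 equiv), K2CO3, DMF, 0 °C to rt
Reagents that add atoms: benzyl bromide, BrCc1ccccc1
Why: Williamson etherification; the hydroxyl hydrogen-bonded to the formyl group is the least nucleophilic and should stay free.

Step 2
Reactants: 2 4,6-bis(benzyloxy)-2-hydroxybenzaldehyde
Product: 3 4,6-bis(benzyloxy)-3-bromo-2-hydroxybenzaldehyde
Conditions: NBS (1.0 equiv), i-Pr2NH (cat.), CH2Cl2, 0 °C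
Reagents that add atoms: N-bromosuccinimide, O=C1CCC(=O)N1Br
Why: Electrophilic aromatic bromination, expected ortho to the free phenol (C3, between OH and OBn) and not at the more hindered C5 between two benzyloxy groups.

Step 3
Reactants: 4 4-(benzyloxy)benzaldehyde
Product: 5 ethyl (E)-3-[4-(benzyloxy)phenyl]acrylate
Conditions: Ph3P=CHCO2Et, toluene, 80 °C
Reagents that add atoms: ethyl (triphenylphosphoranylidene)acetate, CCOC(=O)C=P(c1ccccc1)(c1ccccc1)c1ccccc1
Why: Wittig olefination with a stabilised ylide should give the E-cinnamate.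

Step 4
Reactants: 5 ethyl (E)-3-[4-(benzyloxy)phenyl]acrylate
Product: 6 (E)-3-[4-(benzyloxy)phenyl]prop-2-en-1-ol
Conditions: i-Bu2AlH (2.2 equiv), CH2Cl2, −78 °C
Reagents that add atoms: none
Why: 1,2-Reduction of the conjugated ester by the aluminium hydride leaves the alkene untouched.

Step 5
Reactants: 6 (E)-3-[4-(benzyloxy)phenyl]prop-2-en-1-ol
Product: 7 (E)-3-[4-(benzyloxy)phenyl]allyl methyl carbonate
Conditions: ClCO2Me, pyridine, CH2Cl2, 0 °C
Reagents that add atoms: methyl chloroformate, COC(=O)Cl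
Why: Acylation of the primary allylic alcohol gives the linear carbonate needed for iridium allylation.

Step 6
Reactants: 3 4,6-bis(benzyloxy)-3-bromo-2-hydroxybenzaldehyde; 7 (E)-3-[4-(benzyloxy)phenyl]allyl methyl carbonate
Product: 8 (S)-4,6-bis(benzyloxy)-2-{1-[4-(benzyloxy)phenyl]allyloxy}-3-bromobenzaldehyde (middle-unit block)
Conditions: LiN(SiMe3)2 (1.0 equiv, on 3); [Ir(cod)Cl]2 (2 mol %), L-a (4 mol %), THF, 50 °C
Reagents that add atoms: none
Why: Iridium-catalysed branched-selective asymmetric allylic etherification; the phenoxide attacks the substituted terminus of the allyliridium complex and the ligand sets the benzylic C–O centre (future C2 of the middle unit) by catalyst control.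

Step 7
Reactants: 3 4,6-bis(benzyloxy)-3-bromo-2-hydroxybenzaldehyde; 7 (E)-3-[4-(benzyloxy)phenyl]allyl methyl carbonate
Product: 9 (R)-4,6-bis(benzyloxy)-2-{1-[4-(benzyloxy)phenyl]allyloxy}-3-bromobenzaldehyde
Conditions: LiN(SiMe3)2 (1.0 equiv, on 3); [Ir(cod)Cl]2 (2 mol %), L-b (4 mol %), THF, 50 °C
Reagents that add atoms: none
Why: The same iridium-catalysed asymmetric allylic etherification with the mirror-image ligand should give the enantiomeric ether (future C2 of the lower unit).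

Step 8
Reactants: 2 4,6-bis(benzyloxy)-2-hydroxybenzaldehyde; 7 (E)-3-[4-(benzyloxy)phenyl]allyl methyl carbonate
Product: 10 (R)-4,6-bis(benzyloxy)-2-{1-[4-(benzyloxy)phenyl]allyloxy}benzaldehyde (upper-unit block)
Conditions: LiN(SiMe3)2 (1.0 equiv, on 2); [Ir(cod)Cl]2 (2 mol %), L-b (4 mol %), THF, 50 °C
Reagents that add atoms: none
Why: Iridium-catalysed asymmetric allylic etherification of the less hindered phenoxide sets the future C2 of the upper unit by catalyst control.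

Step 9
Reactants: 9 (R)-bromo allyl ether aldehyde
Product: 11 (R)-1,5-bis(benzyloxy)-2-bromo-3-{1-[4-(benzyloxy)phenyl]allyloxy}-4-vinylbenzene
Conditions: Ph3PCH3Br, KOt-Bu, THF, 0 °C
Reagents that add atoms: methyltriphenylphosphonium bromide, C[P+](c1ccccc1)(c1ccccc1)c1ccccc1.[Br-]
Why: Wittig methylenation of the aldehyde; the ylide should not touch the benzylic ether stereocentre.

Step 10
Reactants: 11 (R)-divinyl ether
Product: 12 (R)-5,7-bis(benzyloxy)-2-[4-(benzyloxy)phenyl]-8-bromo-2H-chromene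
Conditions: second-generation Grubbs catalyst (5 mol %), CH2Cl2, 40 °C
Reagents that add atoms: none
Why: Ring-closing olefin metathesis to the 2H-chromene with loss of ethylene; the stereocentre is not involved.

Step 11
Reactants: 12 (R)-8-bromo-2H-chromene
Product: 14 (2S,3R)-5,7-bis(benzyloxy)-2-[4-(benzyloxy)phenyl]-8-bromochroman-3-ol (2,3-trans), via C3 alkylborane 13 (not isolated)
Conditions: BH3·THF, THF, 0 °C to rt; then NaOH, H2O2
Reagents that add atoms: borane–tetrahydrofuran, [BH3-][O+]1CCCC1 (boron of 13); hydrogen peroxide, OO (oxygen of 14)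
Why: Hydroboration–oxidation; boron adds to C3 (distal to ring A) from the face opposite the C2 aryl group, and stereoretentive oxidation gives the 2,3-trans alcohol.

Step 12
Reactants: 14 2,3-trans 8-bromoflavan-3-ol
Product: 15 (S)-5,7-bis(benzyloxy)-2-[4-(benzyloxy)phenyl]-8-bromochroman-3-one
Conditions: Dess–Martin periodinane, NaHCO3, CH2Cl2, rt
Reagents that add atoms: none
Why: Dess–Martin oxidation under buffered conditions should give the 3-ketone without epimerising C2.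

Step 13
Reactants: 15 8-bromoflavan-3-one
Product: 16 (2S,3S)-5,7-bis(benzyloxy)-2-[4-(benzyloxy)phenyl]-8-bromochroman-3-ol (2,3-cis)
Conditions: LiBH(s-Bu)3, THF, −78 °C
Reagents that add atoms: none
Why: The bulky hydride attacks the C3 ketone from the face opposite the C2 aryl group and gives the 2,3-cis alcohol by substrate control.

Step 14
Reactants: 16 2,3-cis 8-bromoflavan-3-ol
Product: 17 (2S,3S,4R)-5,7-bis(benzyloxy)-2-[4-(benzyloxy)phenyl]-8-bromochromane-3,4-diol (2,3-cis, 3,4-trans)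
Conditions: DDQ (1.5 equiv), CH2Cl2/H2O, rt
Reagents that add atoms: water, O
Why: DDQ benzylic oxidation; hydride abstraction at C4 gives a cation stabilised by the trioxygenated ring A, which water traps anti to the C3 hydroxyl.

Step 15
Reactants: 17 bromoflavan-3,4-diol
Product: 18 3,4-bis-O-(tert-butyldimethylsilyl) ether of 17 (lower-unit block)
Conditions: TBSOTf (3 equiv), 2,6-lutidine, CH2Cl2, −78 to 0 °C
Reagents that add atoms: tert-butyldimethylsilyl triflate, CC(C)(C)[Si](C)(C)OS(=O)(=O)C(F)(F)F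
Why: Silylation with the silyl triflate under basic conditions protects both hydroxyls, the acid-labile benzylic one included.

Step 16
Reactants: 18 lower-unit bromide; 8 middle-unit aldehyde
Product: 20 diarylmethanol joining C8 of the lower unit to the former formyl carbon of 8 (carbinol epimers), via lower-unit aryllithium 19 (not isolated)
Conditions: t-BuLi (2.1 equiv), THF, −78 °C; then 8, −78 to −40 °C
Reagents that add atoms: tert-butyllithium, [Li]C(C)(C)C (lithium of 19)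
Why: Bromine–lithium exchange then 1,2-addition of the aryllithium to the aldehyde, which is faster than exchange with the aryl bromide of 8; the new carbinol centre is removed in step 17.

Step 17
Reactants: 20 diarylmethanol
Product: 21 diaryl ketone (future C4 of the middle unit as C=O)
Conditions: Dess–Martin periodinane, NaHCO3, CH2Cl2, rt
Reagents that add atoms: none
Why: Dess–Martin oxidation of the hindered benzhydrol to the diaryl ketone.

Step 18
Reactants: 21 diaryl ketone with vinyl group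
Product: 23 keto-aldehyde (C4 ketone and C3 aldehyde of the middle unit), via vicinal diol 22 (not isolated)
Conditions: OsO4 (2 mol %), NaIO4 (4 equiv), 2,6-lutidine, dioxane/H2O, rt; used at once
Reagents that add atoms: osmium tetroxide, O=[Os](=O)(=O)=O (oxygen of the new C=O); sodium periodate, [Na+].[O-]I(=O)(=O)=O, and water, O (reoxidise osmium and so supply that oxygen)
Why: Lemieux–Johnson oxidation of the only alkene unmasks the C3 aldehyde under near-neutral conditions that should keep the enolisable C2 centre intact.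

Step 19
Reactants: 23 keto-aldehyde
Product: 24 middle-unit ring C closed as the cis-3,4-diol (2,3-cis; lower-unit aryl on C4 trans to O3)
Conditions: SmI2 (3 equiv), THF, −78 to −20 °C; aq. NH4Cl
Reagents that add atoms: none
Why: SmI2 transfers one electron to a carbonyl group (expected at the diaryl ketone, which is chelated through its ortho oxygens) to give a trivalent-samarium ketyl whose carbon C4 adds to the C3 aldehyde bound to the same metal, and a second electron gives the cis-3,4-diolate. The closest known reaction type is the SmI2-mediated intramolecular ketone–aldehyde pinacol cyclisation to cis-cycloalkane-1,2-diols, including α-oxygenated aldehydes. Ring C of the middle unit closes in the 6-exo-trig mode (C4 onto the carbonyl carbon C3, oxygen exocyclic). The C3/C4 relationship is fixed by the samarium bridge between the two oxygens; the C3/C2 relationship by the resident C2 centre, because with the C2 aryl equatorial the lower-unit aryl on C4 must stand pseudo-axial to avoid the peri 5-benzyloxy group, which leaves C4–O equatorial and forces C3–O axial, cis to the C2 aryl. The step needs chemoselectivity (coupling and not reductive loss of the C2 aryloxy group or of the aryl bromide, and no enolisation of the aldehyde); the six-membered chelate, the low temperature, the absence of HMPA and the non-basic medium should secure it, and the C4 configuration is temporary and erased in step 25.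

Step 20
Reactants: 24 cis-3,4-diol
Product: 25 3-O-TBS ether of 24 (tertiary C4–OH free)
Conditions: TBSOTf (1.2 equiv), 2,6-lutidine, CH2Cl2, −78 °C
Reagents that add atoms: tert-butyldimethylsilyl triflate, CC(C)(C)[Si](C)(C)OS(=O)(=O)C(F)(F)F
Why: Selective silylation of the secondary C3 hydroxyl; the tertiary, doubly benzylic hydroxyl is too hindered to react.

Step 21
Reactants: 25 dimer bromide; 10 upper-unit aldehyde
Product: 27 diarylmethanol joining C8 of the middle unit to the former formyl carbon of 10 (carbinol epimers), via dilithio intermediate 26 (not isolated)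
Conditions: t-BuLi (3.1 equiv), THF, −78 °C; then 10 (1.5 equiv), −78 to −40 °C
Reagents that add atoms: tert-butyllithium, [Li]C(C)(C)C (lithium of 26)
Why: Deprotonation of the tertiary alcohol, bromine–lithium exchange at C8 of the middle unit and 1,2-addition to the aldehyde; the new carbinol centre is removed in step 22.

Step 22
Reactants: 27 diarylmethanol
Product: 28 diaryl ketone (future C4 of the upper unit as C=O)
Conditions: Dess–Martin periodinane, NaHCO3, CH2Cl2, rt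
Reagents that add atoms: none
Why: Dess–Martin oxidation of the secondary benzhydrol; the tertiary alcohol cannot be oxidised.

Step 23
Reactants: 28 diaryl ketone with vinyl group
Product: 30 keto-aldehyde (C4 ketone and C3 aldehyde of the upper unit), via vicinal diol 29 (not isolated)
Conditions: OsO4 (2 mol %), NaIO4 (4 equiv), 2,6-lutidine, dioxane/H2O, rt; used at once
Reagents that add atoms: osmium tetroxide, O=[Os](=O)(=O)=O (oxygen of the new C=O); sodium periodate, [Na+].[O-]I(=O)(=O)=O, and water, O (reoxidise osmium and so supply that oxygen)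
Why: Lemieux–Johnson oxidation of the only alkene unmasks the C3 aldehyde of the upper unit.

Step 24
Reactants: 30 keto-aldehyde
Product: 31 upper-unit ring C closed as the cis-3,4-diol (2,3-cis; middle-unit aryl on C4 trans to O3)
Conditions: SmI2 (3 equiv), THF, −78 to −20 °C; aq. NH4Cl
Reagents that add atoms: none
Why: SmI2-mediated ketone–aldehyde pinacol cyclisation (6-exo-trig) as in step 19; the samarium bridge gives the cis-diol and the pseudo-axial preference of the aryl on C4 places O3 cis to the C2 aryl of the upper unit.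

Step 25
Reactants: 31 bis(tertiary alcohol)
Product: 32 trimer with C4–H in the middle and upper units (both all-cis), three TBS and nine benzyl groups
Conditions: Bu3SnH (6 equiv), CF3CO2H (3 equiv), CH2Cl2, −40 to 0 °C
Reagents that add atoms: none
Why: Ionic hydrogenation, known to give 3,4-cis products from 4-aryl-4-hydroxyflavans: acid ionises both tertiary doubly benzylic alcohols to cations stabilised by two trioxygenated rings and the tin hydride adds to each from the face opposite O3 and the C2 aryl, while the secondary 4-silyloxy group of the lower unit gives a far less stabilised cation and should survive.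

Step 26
Reactants: 32 silylated trimer
Product: 33 nona-O-benzyl trimer (all four aliphatic hydroxyls free)
Conditions: Bu4NF (5 equiv), THF, 0 °C to rt
Reagents that add atoms: none
Why: Fluoride-mediated desilylation removes the three TBS groups without touching benzyl ethers or the benzylic 4-hydroxyl.

Step 27
Reactants: 33 nona-O-benzyl trimer
Product: 34 target trimer
Conditions: H2 (1 atm), Pd(OH)2/C, THF/MeOH, rt; filtration, lyophilisation
Reagents that add atoms: none
Why: Catalytic hydrogenolysis of the nine aryl benzyl ethers under neutral conditions, under which the ring O1–C2 bonds and the secondary benzylic 4-hydroxyl are expected to persist.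

**Compound list**

1 | 2,4,6-trihydroxybenzaldehyde | O=Cc1c(O)cc(O)cc1O | starting material
2 | 4,6-bis(benzyloxy)-2-hydroxybenzaldehyde | O=Cc1c(O)cc(OCc5ccccc5)cc1OCc5ccccc5 | intermediate
3 | 4,6-bis(benzyloxy)-3-bromo-2-hydroxybenzaldehyde | O=Cc1c(O)c(Br)c(OCc5ccccc5)cc1OCc5ccccc5 | intermediate
4 | 4-(benzyloxy)benzaldehyde | O=Cc1ccc(OCc5ccccc5)cc1 | starting material
5 | ethyl (E)-3-[4-(benzyloxy)phenyl]acrylate | CCOC(=O)/C=C/c1ccc(OCc5ccccc5)cc1 | intermediate
6 | (E)-3-[4-(benzyloxy)phenyl]prop-2-en-1-ol | OC/C=C/c1ccc(OCc5ccccc5)cc1 | intermediate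
7 | (E)-3-[4-(benzyloxy)phenyl]allyl methyl carbonate | COC(=O)OC/C=C/c1ccc(OCc5ccccc5)cc1 | intermediate
8 | (S)-4,6-bis(benzyloxy)-2-{1-[4-(benzyloxy)phenyl]allyloxy}-3-bromobenzaldehyde | O=Cc1c(OCc5ccccc5)cc(OCc5ccccc5)c(Br)c1O[C@@H](C=C)c1ccc(OCc5ccccc5)cc1 | intermediate
9 | (R)-4,6-bis(benzyloxy)-2-{1-[4-(benzyloxy)phenyl]allyloxy}-3-bromobenzaldehyde | O=Cc1c(OCc5ccccc5)cc(OCc5ccccc5)c(Br)c1O[C@H](C=C)c1ccc(OCc5ccccc5)cc1 | intermediate
10 | (R)-4,6-bis(benzyloxy)-2-{1-[4-(benzyloxy)phenyl]allyloxy}benzaldehyde | O=Cc1c(OCc5ccccc5)cc(OCc5ccccc5)cc1O[C@H](C=C)c1ccc(OCc5ccccc5)cc1 | intermediate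
11 | (R)-1,5-bis(benzyloxy)-2-bromo-3-{1-[4-(benzyloxy)phenyl]allyloxy}-4-vinylbenzene | C=Cc1c(OCc5ccccc5)cc(OCc5ccccc5)c(Br)c1O[C@H](C=C)c1ccc(OCc5ccccc5)cc1 | intermediate
12 | (R)-5,7-bis(benzyloxy)-2-[4-(benzyloxy)phenyl]-8-bromo-2H-chromene | Brc1c(OCc5ccccc5)cc(OCc5ccccc5)c2c1O[C@@H](c1ccc(OCc5ccccc5)cc1)C=C2 | intermediate
13 | [5,7-bis(benzyloxy)-2-[4-(benzyloxy)phenyl]-8-bromochroman-3-yl]borane, boron trans to the C2 aryl (same C2 configuration as 12) | Brc1c(OCc5ccccc5)cc(OCc5ccccc5)c2c1O[C@@H](c1ccc(OCc5ccccc5)cc1)[C@H](B)C2 | intermediate (not isolated)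
14 | (2S,3R)-5,7-bis(benzyloxy)-2-[4-(benzyloxy)phenyl]-8-bromochroman-3-ol (2,3-trans) | Brc1c(OCc5ccccc5)cc(OCc5ccccc5)c2c1O[C@@H](c1ccc(OCc5ccccc5)cc1)[C@H](O)C2 | intermediate
15 | (S)-5,7-bis(benzyloxy)-2-[4-(benzyloxy)phenyl]-8-bromochroman-3-one | Brc1c(OCc5ccccc5)cc(OCc5ccccc5)c2c1O[C@@H](c1ccc(OCc5ccccc5)cc1)C(=O)C2 | intermediate
16 | (2S,3S)-5,7-bis(benzyloxy)-2-[4-(benzyloxy)phenyl]-8-bromochroman-3-ol (2,3-cis) | Brc1c(OCc5ccccc5)cc(OCc5ccccc5)c2c1O[C@@H](c1ccc(OCc5ccccc5)cc1)[C@@H](O)C2 | intermediate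
17 | (2S,3S,4R)-5,7-bis(benzyloxy)-2-[4-(benzyloxy)phenyl]-8-bromochromane-3,4-diol (2,3-cis, 3,4-trans) | Brc1c(OCc5ccccc5)cc(OCc5ccccc5)c2c1O[C@@H](c1ccc(OCc5ccccc5)cc1)[C@@H](O)[C@@H]2O | intermediate
18 | 3,4-bis-O-(tert-butyldimethylsilyl) ether of 17 (2,3-cis, 3,4-trans) | Brc1c(OCc5ccccc5)cc(OCc5ccccc5)c2c1O[C@@H](c1ccc(OCc5ccccc5)cc1)[C@@H](O[Si](C)(C)C(C)(C)C)[C@@H]2O[Si](C)(C)C(C)(C)C | intermediate
19 | 8-lithio analogue of 18 | [Li]c1c(OCc5ccccc5)cc(OCc5ccccc5)c2c1O[C@@H](c1ccc(OCc5ccccc5)cc1)[C@@H](O[Si](C)(C)C(C)(C)C)[C@@H]2O[Si](C)(C)C(C)(C)C | intermediate (not isolated)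
20 | [4,6-bis(benzyloxy)-3-bromo-2-{(S)-1-[4-(benzyloxy)phenyl]allyloxy}phenyl][lower-unit chroman-8-yl of 18]methanol, carbinol epimers | OC(c1c(OCc5ccccc5)cc(OCc5ccccc5)c(Br)c1O[C@@H](C=C)c1ccc(OCc5ccccc5)cc1)c1c(OCc5ccccc5)cc(OCc5ccccc5)c2c1O[C@@H](c1ccc(OCc5ccccc5)cc1)[C@@H](O[Si](C)(C)C(C)(C)C)[C@@H]2O[Si](C)(C)C(C)(C)C | intermediate
21 | diaryl ketone from 20 | O=C(c1c(OCc5ccccc5)cc(OCc5ccccc5)c(Br)c1O[C@@H](C=C)c1ccc(OCc5ccccc5)cc1)c1c(OCc5ccccc5)cc(OCc5ccccc5)c2c1O[C@@H](c1ccc(OCc5ccccc5)cc1)[C@@H](O[Si](C)(C)C(C)(C)C)[C@@H]2O[Si](C)(C)C(C)(C)C | intermediate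
22 | vicinal diol from dihydroxylation of the vinyl group of 21 (diol carbinol epimers) | O=C(c1c(OCc5ccccc5)cc(OCc5ccccc5)c(Br)c1O[C@@H](C(O)CO)c1ccc(OCc5ccccc5)cc1)c1c(OCc5ccccc5)cc(OCc5ccccc5)c2c1O[C@@H](c1ccc(OCc5ccccc5)cc1)[C@@H](O[Si](C)(C)C(C)(C)C)[C@@H]2O[Si](C)(C)C(C)(C)C | intermediate (not isolated)
23 | keto-aldehyde: as 21 with the vinyl group replaced by CHO (aryloxy-bearing carbon of unchanged configuration) | O=C(c1c(OCc5ccccc5)cc(OCc5ccccc5)c(Br)c1O[C@@H](C=O)c1ccc(OCc5ccccc5)cc1)c1c(OCc5ccccc5)cc(OCc5ccccc5)c2c1O[C@@H](c1ccc(OCc5ccccc5)cc1)[C@@H](O[Si](C)(C)C(C)(C)C)[C@@H]2O[Si](C)(C)C(C)(C)C | intermediate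
24 | middle–lower dimer: (2R)-5,7-bis(benzyloxy)-2-[4-(benzyloxy)phenyl]-8-bromo-4-[lower-unit chroman-8-yl of 18]chromane-3,4-diol; 3-OH and 4-OH cis to each other and to the C2 aryl, C4 aryl trans | c5ccccc5COc1ccc([C@H]2Oc3c(c(OCc5ccccc5)cc(OCc5ccccc5)c3Br)[C@](O)(c3c(OCc5ccccc5)cc(OCc5ccccc5)c4c3O[C@@H](c3ccc(OCc5ccccc5)cc3)[C@@H](O[Si](C)(C)C(C)(C)C)[C@@H]4O[Si](C)(C)C(C)(C)C)[C@H]2O)cc1 | intermediate
25 | 3-O-TBS ether of 24 (tertiary 4-OH free) | c5ccccc5COc1ccc([C@H]2Oc3c(c(OCc5ccccc5)cc(OCc5ccccc5)c3Br)[C@](O)(c3c(OCc5ccccc5)cc(OCc5ccccc5)c4c3O[C@@H](c3ccc(OCc5ccccc5)cc3)[C@@H](O[Si](C)(C)C(C)(C)C)[C@@H]4O[Si](C)(C)C(C)(C)C)[C@H]2O[Si](C)(C)C(C)(C)C)cc1 | intermediate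
26 | dilithio derivative of 25 (C8–Li of the middle unit, C4–OLi) | c5ccccc5COc1ccc([C@H]2Oc3c(c(OCc5ccccc5)cc(OCc5ccccc5)c3[Li])[C@](O[Li])(c3c(OCc5ccccc5)cc(OCc5ccccc5)c4c3O[C@@H](c3ccc(OCc5ccccc5)cc3)[C@@H](O[Si](C)(C)C(C)(C)C)[C@@H]4O[Si](C)(C)C(C)(C)C)[C@H]2O[Si](C)(C)C(C)(C)C)cc1 | intermediate (not isolated)
27 | as 25 with Br replaced by CH(OH)–aryl, aryl = 2,4-bis(benzyloxy)-6-{(R)-1-[4-(benzyloxy)phenyl]allyloxy}phenyl; carbinol epimers | c5ccccc5COc1ccc([C@H]2Oc3c(c(OCc5ccccc5)cc(OCc5ccccc5)c3C(O)c3c(OCc5ccccc5)cc(OCc5ccccc5)cc3O[C@H](C=C)c3ccc(OCc5ccccc5)cc3)[C@](O)(c3c(OCc5ccccc5)cc(OCc5ccccc5)c4c3O[C@@H](c3ccc(OCc5ccccc5)cc3)[C@@H](O[Si](C)(C)C(C)(C)C)[C@@H]4O[Si](C)(C)C(C)(C)C)[C@H]2O[Si](C)(C)C(C)(C)C)cc1 | intermediate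
28 | diaryl ketone from 27 | c5ccccc5COc1ccc([C@H]2Oc3c(c(OCc5ccccc5)cc(OCc5ccccc5)c3C(=O)c3c(OCc5ccccc5)cc(OCc5ccccc5)cc3O[C@H](C=C)c3ccc(OCc5ccccc5)cc3)[C@](O)(c3c(OCc5ccccc5)cc(OCc5ccccc5)c4c3O[C@@H](c3ccc(OCc5ccccc5)cc3)[C@@H](O[Si](C)(C)C(C)(C)C)[C@@H]4O[Si](C)(C)C(C)(C)C)[C@H]2O[Si](C)(C)C(C)(C)C)cc1 | intermediate
29 | vicinal diol from dihydroxylation of the vinyl group of 28 (diol carbinol epimers) | c5ccccc5COc1ccc([C@H]2Oc3c(c(OCc5ccccc5)cc(OCc5ccccc5)c3C(=O)c3c(OCc5ccccc5)cc(OCc5ccccc5)cc3O[C@H](C(O)CO)c3ccc(OCc5ccccc5)cc3)[C@](O)(c3c(OCc5ccccc5)cc(OCc5ccccc5)c4c3O[C@@H](c3ccc(OCc5ccccc5)cc3)[C@@H](O[Si](C)(C)C(C)(C)C)[C@@H]4O[Si](C)(C)C(C)(C)C)[C@H]2O[Si](C)(C)C(C)(C)C)cc1 | intermediate (not isolated)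
30 | keto-aldehyde: as 28 with the vinyl group replaced by CHO | c5ccccc5COc1ccc([C@H]2Oc3c(c(OCc5ccccc5)cc(OCc5ccccc5)c3C(=O)c3c(OCc5ccccc5)cc(OCc5ccccc5)cc3O[C@H](C=O)c3ccc(OCc5ccccc5)cc3)[C@](O)(c3c(OCc5ccccc5)cc(OCc5ccccc5)c4c3O[C@@H](c3ccc(OCc5ccccc5)cc3)[C@@H](O[Si](C)(C)C(C)(C)C)[C@@H]4O[Si](C)(C)C(C)(C)C)[C@H]2O[Si](C)(C)C(C)(C)C)cc1 | intermediate
31 | trimer with both interflavan C4 centres as tertiary alcohols: upper unit (2S) cis-3,4-diol with 3-OH cis to its C2 aryl and the C4 aryl trans; middle unit as in 25 | c5ccccc5COc1ccc([C@H]2Oc3c(c(OCc5ccccc5)cc(OCc5ccccc5)c3[C@]3(O)c4c(OCc5ccccc5)cc(OCc5ccccc5)cc4O[C@@H](c4ccc(OCc5ccccc5)cc4)[C@H]3O)[C@](O)(c3c(OCc5ccccc5)cc(OCc5ccccc5)c4c3O[C@@H](c3ccc(OCc5ccccc5)cc3)[C@@H](O[Si](C)(C)C(C)(C)C)[C@@H]4O[Si](C)(C)C(C)(C)C)[C@H]2O[Si](C)(C)C(C)(C)C)cc1 | intermediate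
32 | nona-O-benzyl trimer carrying TBS on O3 of the middle unit and on O3 and O4 of the lower unit; upper and middle units all-cis at C2/C3/C4 | c5ccccc5COc1ccc([C@H]2Oc3c(c(OCc5ccccc5)cc(OCc5ccccc5)c3[C@H]3c4c(OCc5ccccc5)cc(OCc5ccccc5)cc4O[C@@H](c4ccc(OCc5ccccc5)cc4)[C@H]3O)[C@@H](c3c(OCc5ccccc5)cc(OCc5ccccc5)c4c3O[C@@H](c3ccc(OCc5ccccc5)cc3)[C@@H](O[Si](C)(C)C(C)(C)C)[C@@H]4O[Si](C)(C)C(C)(C)C)[C@H]2O[Si](C)(C)C(C)(C)C)cc1 | intermediate
33 | nona-O-benzyl ether of the target (all phenols benzylated, four aliphatic OH free) | c5ccccc5COc1ccc([C@H]2Oc3c(c(OCc5ccccc5)cc(OCc5ccccc5)c3[C@H]3c4c(OCc5ccccc5)cc(OCc5ccccc5)cc4O[C@@H](c4ccc(OCc5ccccc5)cc4)[C@H]3O)[C@@H](c3c(OCc5ccccc5)cc(OCc5ccccc5)c4c3O[C@@H](c3ccc(OCc5ccccc5)cc3)[C@@H](O)[C@@H]4O)[C@H]2O)cc1 | intermediate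
34 | ent-epiafzelechin-(4β→8)-epiafzelechin-(4α→8)-(2S,3S,4R)-2-(4-hydroxyphenyl)chromane-3,4,5,7-tetrol (upper unit 2S,3S all-cis; middle unit 2R,3R all-cis) | Oc1ccc([C@H]2Oc3c(c(O)cc(O)c3[C@H]3c4c(O)cc(O)cc4O[C@@H](c4ccc(O)cc4)[C@H]3O)[C@@H](c3c(O)cc(O)c4c3O[C@@H](c3ccc(O)cc3)[C@@H](O)[C@@H]4O)[C@H]2O)cc1 | target

**Totals**

Total step count: 27.
Longest linear sequence: 23 steps (4 → 5 → 6 → 7 → 9 → 11 → 12 → 14 → 15 → 16 → 17 → 18 → 20 → 21 → 23 → 24 → 25 → 27 → 28 → 30 → 31 → 32 → 33 → 34; steps 3–5, 7, 9–27).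

**Steps most likely to fail**

Step 19. The aldehyde may be reduced first and its ketyl may expel the C2 aryloxy group (reductive opening of the O1–C2 ether). The carbonyl groups may also be reduced without C–C bond formation at the crowded C4, or the closure may show poor facial selectivity at C3. The fallback builds middle ring C before the lower aryl is attached and makes the C4 carbinol by organolithium addition. It sets out from 8. Wittig methylenation (Ph3PCH3Br, KOt-Bu) should give (S)-1,5-bis(benzyloxy)-2-bromo-3-{1-[4-(benzyloxy)phenyl]allyloxy}-4-vinylbenzene F1. Ring-closing metathesis with the second-generation Grubbs catalyst should give the (S)-8-bromo-2H-chromene F2. Hydroboration–oxidation should give the 2,3-trans (2R,3S)-chroman-3-ol F3, and Dess–Martin oxidation the (R)-chroman-3-one F4. LiBH(s-Bu)3 should give the 2,3-cis (2R,3R)-chroman-3-ol F5, and TBSOTf/2,6-lutidine its 3-O-TBS ether F6. DDQ/water should give the 3,4-trans 4-hydroxy compound F7, and Dess–Martin oxidation the 3-silyloxychroman-4-one F8. The aryllithium 19 (from 18, t-BuLi, −78 °C) should then add to F8 from the face opposite the 3-silyloxy group. This gives 25 directly, where the route resumes at step 21.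

Step 25. The 4-silyloxy group of the lower unit may also ionise, so the lower C4–O would be lost by over-reduction or desilylation. The fallback removes that group from danger as a ketone and sets out from 31. Bu4NF should give the hexaol F9. MnO2 (CH2Cl2) should oxidise only the secondary benzylic 4-hydroxyl of the lower unit to the 3-hydroxychroman-4-one F10. Bu3SnH/CF3CO2H should then reduce the two tertiary alcohols, the aryl ketone being inert, to the all-cis ketone F11. Hydroxyl-directed Saksena–Evans reduction with Me4NBH(OAc)3 (MeCN/AcOH, −20 °C) should deliver hydride syn to the 3-OH. This gives the 3,4-trans diol 33, where the route resumes at step 27.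

Step 6 (and likewise step 7). The 2,6-disubstituted, weakly nucleophilic phenoxide may react slowly, with erosion of branched selectivity and enantioselectivity through reversible ionisation of the product. The fallback takes the stereocentre from an epoxide and sets out from 6 and 3. Sharpless asymmetric epoxidation of 6 (Ti(Oi-Pr)4, diethyl L-tartrate, t-BuOOH, 4 Å sieves, −20 °C) should give [(2S,3S)-3-(4-benzyloxyphenyl)oxiran-2-yl]methanol F12. The phenoxide of 3 (Cs2CO3, DMF, 60 °C) should open it at the benzylic carbon with inversion to give the aryloxy diol F13. Thiocarbonyldiimidazole should give the cyclic thiocarbonate F14. Corey–Winter olefination (1,3-dimethyl-2-phenyl-1,3,2-diazaphospholidine, 40 °C) should restore the vinyl group and give 8. With diethyl D-tartrate the same sequence would serve 9.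

Further compounds
F1 | step 19 | (S)-1,5-bis(benzyloxy)-2-bromo-3-{1-[4-(benzyloxy)phenyl]allyloxy}-4-vinylbenzene | C=Cc1c(OCc5ccccc5)cc(OCc5ccccc5)c(Br)c1O[C@@H](C=C)c1ccc(OCc5ccccc5)cc1
F2 | step 19 | (S)-5,7-bis(benzyloxy)-2-[4-(benzyloxy)phenyl]-8-bromo-2H-chromene | Brc1c(OCc5ccccc5)cc(OCc5ccccc5)c2c1O[C@H](c1ccc(OCc5ccccc5)cc1)C=C2
F3 | step 19 | (2R,3S)-5,7-bis(benzyloxy)-2-[4-(benzyloxy)phenyl]-8-bromochroman-3-ol (2,3-trans) | Brc1c(OCc5ccccc5)cc(OCc5ccccc5)c2c1O[C@H](c1ccc(OCc5ccccc5)cc1)[C@@H](O)C2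
F4 | step 19 | (R)-5,7-bis(benzyloxy)-2-[4-(benzyloxy)phenyl]-8-bromochroman-3-one | Brc1c(OCc5ccccc5)cc(OCc5ccccc5)c2c1O[C@H](c1ccc(OCc5ccccc5)cc1)C(=O)C2
F5 | step 19 | (2R,3R)-5,7-bis(benzyloxy)-2-[4-(benzyloxy)phenyl]-8-bromochroman-3-ol (2,3-cis) | Brc1c(OCc5ccccc5)cc(OCc5ccccc5)c2c1O[C@H](c1ccc(OCc5ccccc5)cc1)[C@H](O)C2
F6 | step 19 | 3-O-(tert-butyldimethylsilyl) ether of F5 | Brc1c(OCc5ccccc5)cc(OCc5ccccc5)c2c1O[C@H](c1ccc(OCc5ccccc5)cc1)[C@H](O[Si](C)(C)C(C)(C)C)C2
F7 | step 19 | 4-hydroxy derivative of F6 (2,3-cis, 3,4-trans) | Brc1c(OCc5ccccc5)cc(OCc5ccccc5)c2c1O[C@H](c1ccc(OCc5ccccc5)cc1)[C@H](O[Si](C)(C)C(C)(C)C)[C@H]2O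
F8 | step 19 | (2R)-2,3-cis-5,7-bis(benzyloxy)-2-[4-(benzyloxy)phenyl]-8-bromo-3-(tert-butyldimethylsilyloxy)chroman-4-one | Brc1c(OCc5ccccc5)cc(OCc5ccccc5)c2c1O[C@H](c1ccc(OCc5ccccc5)cc1)[C@H](O[Si](C)(C)C(C)(C)C)C2=O
F9 | step 25 | hexaol: 31 without its three silyl groups | c5ccccc5COc1ccc([C@H]2Oc3c(c(OCc5ccccc5)cc(OCc5ccccc5)c3[C@]3(O)c4c(OCc5ccccc5)cc(OCc5ccccc5)cc4O[C@@H](c4ccc(OCc5ccccc5)cc4)[C@H]3O)[C@](O)(c3c(OCc5ccccc5)cc(OCc5ccccc5)c4c3O[C@@H](c3ccc(OCc5ccccc5)cc3)[C@@H](O)[C@@H]4O)[C@H]2O)cc1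
F10 | step 25 | F9 with C4 of the lower unit oxidised to the ketone | c5ccccc5COc1ccc([C@H]2Oc3c(c(OCc5ccccc5)cc(OCc5ccccc5)c3[C@]3(O)c4c(OCc5ccccc5)cc(OCc5ccccc5)cc4O[C@@H](c4ccc(OCc5ccccc5)cc4)[C@H]3O)[C@](O)(c3c(OCc5ccccc5)cc(OCc5ccccc5)c4c3O[C@@H](c3ccc(OCc5ccccc5)cc3)[C@@H](O)C4=O)[C@H]2O)cc1
F11 | step 25 | nona-O-benzyl trimer with C4–H in the upper and middle units (all-cis) and the lower unit as the 2,3-cis-3-hydroxychroman-4-one | c5ccccc5COc1ccc([C@H]2Oc3c(c(OCc5ccccc5)cc(OCc5ccccc5)c3[C@H]3c4c(OCc5ccccc5)cc(OCc5ccccc5)cc4O[C@@H](c4ccc(OCc5ccccc5)cc4)[C@H]3O)[C@@H](c3c(OCc5ccccc5)cc(OCc5ccccc5)c4c3O[C@@H](c3ccc(OCc5ccccc5)cc3)[C@@H](O)C4=O)[C@H]2O)cc1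
F12 | step 6 | [(2S,3S)-3-(4-benzyloxyphenyl)oxiran-2-yl]methanol | OC[C@@H]1O[C@H]1c1ccc(OCc5ccccc5)cc1
F13 | step 6 | 4,6-bis(benzyloxy)-3-bromo-2-{1-[4-(benzyloxy)phenyl]-2,3-dihydroxypropoxy}benzaldehyde, benzylic centre as in 8, carbinol centre retained from F12 | O=Cc1c(OCc5ccccc5)cc(OCc5ccccc5)c(Br)c1O[C@@H]([C@@H](O)CO)c1ccc(OCc5ccccc5)cc1
F14 | step 6 | cyclic thiocarbonate (1,3-dioxolane-2-thione) of F13 | O=Cc1c(OCc5ccccc5)cc(OCc5ccccc5)c(Br)c1O[C@@H]([C@@H]2COC(=S)O2)c1ccc(OCc5ccccc5)cc1
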